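## Retrosynthetic overview

1. The target is cut at the sp2–sp3 bond between the E-alkene CH and the tertiary carbinol carbon. The forward reaction is a catalytic asymmetric 1,2-addition of an (E)-alkenylzinc, made in the flask from terminal alkyne 7, to methyl ketone 9. This one operation makes the bond, the E-alkene and the (R)-carbinol, and brings in the side-chain isobutyrate.
2. Enabling feature: the acyclic carbinol carbon (CH3, OH, CH2O-acyl) sits directly on an E-1,2-disubstituted alkene that is skipped (1,4) to the exocyclic C=CH2. This is the retron of a syn-hydrometalated terminal alkyne of a 1,4-enyne adding to a ketone. The cyclohexene ring takes no part.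
3. Enyne 7 comes from allylic chloride 6 (ene-type chlorination of the isopropenyl group) and ethynyl Grignard under copper catalysis. The ring ketone is carried as a silyl-protected carbinol.
4. No ring is formed. The single carbocycle and its stereocenter come from (+)-trans-limonene oxide 1. Two epoxide-to-allylic-alcohol isomerizations around a hydroxyl-directed epoxidation give the ring-carbinol/CH2OH pattern of diol 4.
5. Endgame: desilylation, primary-selective isobutyrylation, allylic oxidation to the enone.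

Key step: step 8

Remark 1: pure (+)-trans-limonene oxide is used so that every intermediate is one diastereomer; the commercial cis/trans mixture would serve equally, because the carbinol center it sets is oxidized in step 11.

Remark 2 (assumption): the Ti/bis(sulfonamide) diol catalyst is assumed to distinguish the ketone faces only by substituent size (CH2OC(O)iPr larger than CH3). "L*" means the antipode of trans-N,N'-cyclohexane-1,2-diylbis(2-hydroxycamphor-10-sulfonamide) that delivers the alkenyl group to the Re face of 9; a model addition should confirm the sense before use.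

## Route

Step 1
Reactants: 1 (+)-trans-limonene oxide
Product: 2 (1R,5R)-2-methylidene-5-(prop-1-en-2-yl)cyclohexan-1-ol
Conditions: Et2AlTMP (from TMP, n-BuLi, Et2AlCl), toluene, 0 °C; aq. Rochelle salt
Reagents that add atoms: none
Why: Aluminium amide epoxide-to-allylic-alcohol isomerization: Al binds the epoxide oxygen and the amide removes a syn methyl proton, giving the exocyclic methylene, while the carbinol keeps the configuration of the epoxide CH carbon, whose C–O bond is not broken.

Step 2
Reactants: 2 (1R,5R)-2-methylidene-5-(prop-1-en-2-yl)cyclohexan-1-ol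
Product: 3 (3R,4R,6R)-6-(prop-1-en-2-yl)-1-oxaspiro[2.5]octan-4-ol
Conditions: VO(acac)2 (2 mol %), t-BuOOH, CH2Cl2, 0 °C to rt
Reagents that add atoms: tert-butyl hydroperoxide, CC(C)(C)OO
Why: Vanadium-catalysed hydroxyl-directed epoxidation should touch only the allylic-alcohol alkene and leave the isopropenyl group, delivering oxygen syn to OH; the new spiro center is erased in step 3, so its configuration is immaterial.

Step 3
Reactants: 3 (3R,4R,6R)-6-(prop-1-en-2-yl)-1-oxaspiro[2.5]octan-4-ol
Product: 4 (1R,5R)-2-(hydroxymethyl)-5-(prop-1-en-2-yl)cyclohex-2-en-1-ol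
Conditions: Et2AlTMP (3 equiv; from TMP, n-BuLi, Et2AlCl), toluene, 0 °C to rt; aq. Rochelle salt
Reagents that add atoms: none
Why: The same aluminium amide isomerization on a 2,2-disubstituted epoxide: syn removal of a ring CH2 proton next to the spiro carbon should open the tertiary C–O bond and give the endocyclic trisubstituted alkene with the primary allylic alcohol.

Step 4
Reactants: 4 (1R,5R)-2-(hydroxymethyl)-5-(prop-1-en-2-yl)cyclohex-2-en-1-ol
Product: 5 (1R,5R)-1-(tert-butyldimethylsilyloxy)-2-[(tert-butyldimethylsilyloxy)methyl]-5-(prop-1-en-2-yl)cyclohex-2-ene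
Conditions: TBSCl (2.5 equiv), imidazole, DMF, rt
Reagents that add atoms: tert-butyldimethylsilyl chloride, CC(C)(C)[Si](C)(C)Cl
Why: Standard silyl ether formation protects both hydroxyls for the Grignard and Zr–H steps and further deactivates and shields the ring alkene.

Step 5
Reactants: 5 (1R,5R)-1-(tert-butyldimethylsilyloxy)-2-[(tert-butyldimethylsilyloxy)methyl]-5-(prop-1-en-2-yl)cyclohex-2-ene
Product: 6 (1R,5R)-1-(tert-butyldimethylsilyloxy)-2-[(tert-butyldimethylsilyloxy)methyl]-5-(3-chloroprop-1-en-2-yl)cyclohex-2-ene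
Conditions: Ca(OCl)2, CO2 (s), CH2Cl2/H2O, 0 °C
Reagents that add atoms: calcium hypochlorite, [Ca+2].[O-]Cl.[O-]Cl
Why: Ene-type allylic chlorination by HOCl should take the electron-rich isopropenyl group (Cl+ on the CH2 terminus, proton loss from the methyl), because the ring alkene is deactivated by two allylic silyloxy groups and sterically screened.

Step 6
Reactants: 6 (1R,5R)-1-(tert-butyldimethylsilyloxy)-2-[(tert-butyldimethylsilyloxy)methyl]-5-(3-chloroprop-1-en-2-yl)cyclohex-2-ene
Product: 7 (1R,5R)-1-(tert-butyldimethylsilyloxy)-2-[(tert-butyldimethylsilyloxy)methyl]-5-(pent-1-en-4-yn-2-yl)cyclohex-2-ene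
Conditions: HC≡CMgBr, CuCl (10 mol %), THF, 0 °C to rt
Reagents that add atoms: ethynylmagnesium bromide, C#C[Mg]Br
Why: Copper-catalysed coupling of an alkynyl Grignard reagent with a 2-substituted allylic chloride is the classical entry to 1,4-enynes; SN2 and SN2' paths give the same product because both allyl termini are CH2.

Step 7
Reactants: 8 hydroxyacetone
Product: 9 2-oxopropyl 2-methylpropanoate
Conditions: i-PrCOCl, pyridine, CH2Cl2, 0 °C
Reagents that add atoms: isobutyryl chloride, CC(C)C(=O)Cl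
Why: Simple acylation of the primary hydroxyl under mild base gives the ketone partner with the side-chain ester already in place.

Step 8
Reactants: 7 (1R,5R)-1-(tert-butyldimethylsilyloxy)-2-[(tert-butyldimethylsilyloxy)methyl]-5-(pent-1-en-4-yn-2-yl)cyclohex-2-ene; 9 2-oxopropyl 2-methylpropanoate
Product: 12 (2R,3E)-6-[(1R,5R)-5-(tert-butyldimethylsilyloxy)-4-[(tert-butyldimethylsilyloxy)methyl]cyclohex-3-en-1-yl]-2-hydroxy-2-methylhepta-3,6-dien-1-yl 2-methylpropanoate, via (E)-alkenylzirconocene chloride 10 (not isolated), via (E)-alkenyl(methyl)zinc 11 (not isolated)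
Conditions: Cp2Zr(H)Cl (1.1 equiv), CH2Cl2, rt; then Me2Zn, toluene, −78 °C; then L* (10 mol %), Ti(Oi-Pr)4 (1.2 equiv), 9 (2 equiv), toluene, rt; aq. NH4Cl
Reagents that add atoms: none
Why: Syn-hydrozirconation places Zr on the terminal alkyne carbon to give 10, Zr-to-Zn exchange with Me2Zn gives 11, and the chiral titanium bis(sulfonamide) diolate activates the ketone of 9 so that the alkenyl group, which transfers in preference to methyl, adds to C=O. The closest known reaction is the catalytic asymmetric vinylation of ketones by hydrozirconation, zinc transmetalation and Ti/bis(sulfonamide) diol catalysis, which is the same reaction type applied to a new ketone. No ring is closed. The new (R)-carbinol center is set by the ligand through Re-face attack; the ring stereocenters are too remote to matter. E geometry follows from syn addition of Zr–H; chemoselectivity should follow from the much higher reactivity of the terminal alkyne over the 1,1-disubstituted and trisubstituted alkenes, the inertness of silyl ethers, and the failure of alkenylzinc species to add to esters. The facial selectivity rests on the size difference between CH3 and CH2OC(O)iPr and is the weakest point of the step.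

Step 9
Reactants: 12 (2R,3E)-6-[(1R,5R)-5-(tert-butyldimethylsilyloxy)-4-[(tert-butyldimethylsilyloxy)methyl]cyclohex-3-en-1-yl]-2-hydroxy-2-methylhepta-3,6-dien-1-yl 2-methylpropanoate
Product: 13 (2R,3E)-2-hydroxy-6-[(1R,5R)-5-hydroxy-4-(hydroxymethyl)cyclohex-3-en-1-yl]-2-methylhepta-3,6-dien-1-yl 2-methylpropanoate
Conditions: HF·pyridine, pyridine, THF, 0 °C to rt
Reagents that add atoms: none
Why: Buffered fluoride desilylation should remove both silyl ethers without ester cleavage, acyl migration or ionization of the tertiary allylic alcohol.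

Step 10
Reactants: 13 (2R,3E)-2-hydroxy-6-[(1R,5R)-5-hydroxy-4-(hydroxymethyl)cyclohex-3-en-1-yl]-2-methylhepta-3,6-dien-1-yl 2-methylpropanoate
Product: 14 (2R,3E)-2-hydroxy-6-[(1R,5R)-5-hydroxy-4-{[(2-methylpropanoyl)oxy]methyl}cyclohex-3-en-1-yl]-2-methylhepta-3,6-dien-1-yl 2-methylpropanoate
Conditions: i-PrCOCl (1.05 equiv), 2,4,6-collidine, CH2Cl2, −78 to −40 °C
Reagents that add atoms: isobutyryl chloride, CC(C)C(=O)Cl
Why: Kinetically controlled acylation with a branched acyl chloride and a hindered base should select the primary allylic hydroxyl over the secondary ring hydroxyl and the unreactive tertiary one.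

Step 11
Reactants: 14 (2R,3E)-2-hydroxy-6-[(1R,5R)-5-hydroxy-4-{[(2-methylpropanoyl)oxy]methyl}cyclohex-3-en-1-yl]-2-methylhepta-3,6-dien-1-yl 2-methylpropanoate
Product: 15 (2R,3E)-2-hydroxy-2-methyl-6-[(1R)-4-{[(2-methylpropanoyl)oxy]methyl}-5-oxocyclohex-3-en-1-yl]hepta-3,6-dien-1-yl 2-methylpropanoate (target)
Conditions: MnO2 (activated, excess), CH2Cl2, rt
Reagents that add atoms: none
Why: Manganese dioxide oxidizes only the secondary allylic alcohol to the enone; the tertiary allylic alcohol cannot be oxidized and the ring stereocenter, β to the new carbonyl, cannot epimerize.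

## Compound list

1 | (+)-trans-limonene oxide, (1S,4R,6R)-1-methyl-4-(prop-1-en-2-yl)-7-oxabicyclo[4.1.0]heptane | C=C(C)[C@@H]1CC[C@]2(C)O[C@@H]2C1 | starting material
2 | (1R,5R)-2-methylidene-5-(prop-1-en-2-yl)cyclohexan-1-ol | C=C(C)[C@@H]1CCC(=C)[C@H](O)C1 | intermediate
3 | (3R,4R,6R)-6-(prop-1-en-2-yl)-1-oxaspiro[2.5]octan-4-ol | C=C(C)[C@@H]1CC[C@@]2(CO2)[C@H](O)C1 | intermediate
4 | (1R,5R)-2-(hydroxymethyl)-5-(prop-1-en-2-yl)cyclohex-2-en-1-ol | C=C(C)[C@@H]1CC=C(CO)[C@H](O)C1 | intermediate
5 | (1R,5R)-1-(tert-butyldimethylsilyloxy)-2-[(tert-butyldimethylsilyloxy)methyl]-5-(prop-1-en-2-yl)cyclohex-2-ene | C=C(C)[C@@H]1CC=C(CO[Si](C)(C)C(C)(C)C)[C@H](O[Si](C)(C)C(C)(C)C)C1 | intermediate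
6 | (1R,5R)-1-(tert-butyldimethylsilyloxy)-2-[(tert-butyldimethylsilyloxy)methyl]-5-(3-chloroprop-1-en-2-yl)cyclohex-2-ene | C=C(CCl)[C@@H]1CC=C(CO[Si](C)(C)C(C)(C)C)[C@H](O[Si](C)(C)C(C)(C)C)C1 | intermediate
7 | (1R,5R)-1-(tert-butyldimethylsilyloxy)-2-[(tert-butyldimethylsilyloxy)methyl]-5-(pent-1-en-4-yn-2-yl)cyclohex-2-ene | C#CCC(=C)[C@@H]1CC=C(CO[Si](C)(C)C(C)(C)C)[C@H](O[Si](C)(C)C(C)(C)C)C1 | intermediate
8 | hydroxyacetone | CC(=O)CO | starting material
9 | 2-oxopropyl 2-methylpropanoate | CC(=O)COC(=O)C(C)C | intermediate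
10 | chloridobis(cyclopentadienyl){(1E)-4-[(1R,5R)-5-(tert-butyldimethylsilyloxy)-4-[(tert-butyldimethylsilyloxy)methyl]cyclohex-3-en-1-yl]penta-1,4-dien-1-yl}zirconium (Cp rings drawn σ-bonded) | Cl[Zr](C1C=CC=C1)(C1C=CC=C1)/C=C/CC(=C)[C@@H]1CC=C(CO[Si](C)(C)C(C)(C)C)[C@H](O[Si](C)(C)C(C)(C)C)C1 | intermediate
11 | methyl{(1E)-4-[(1R,5R)-5-(tert-butyldimethylsilyloxy)-4-[(tert-butyldimethylsilyloxy)methyl]cyclohex-3-en-1-yl]penta-1,4-dien-1-yl}zinc | C[Zn]/C=C/CC(=C)[C@@H]1CC=C(CO[Si](C)(C)C(C)(C)C)[C@H](O[Si](C)(C)C(C)(C)C)C1 | intermediate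
12 | (2R,3E)-6-[(1R,5R)-5-(tert-butyldimethylsilyloxy)-4-[(tert-butyldimethylsilyloxy)methyl]cyclohex-3-en-1-yl]-2-hydroxy-2-methylhepta-3,6-dien-1-yl 2-methylpropanoate | C=C(C/C=C/[C@@](C)(O)COC(=O)C(C)C)[C@@H]1CC=C(CO[Si](C)(C)C(C)(C)C)[C@H](O[Si](C)(C)C(C)(C)C)C1 | intermediate
13 | (2R,3E)-2-hydroxy-6-[(1R,5R)-5-hydroxy-4-(hydroxymethyl)cyclohex-3-en-1-yl]-2-methylhepta-3,6-dien-1-yl 2-methylpropanoate | C=C(C/C=C/[C@@](C)(O)COC(=O)C(C)C)[C@@H]1CC=C(CO)[C@H](O)C1 | intermediate
14 | (2R,3E)-2-hydroxy-6-[(1R,5R)-5-hydroxy-4-{[(2-methylpropanoyl)oxy]methyl}cyclohex-3-en-1-yl]-2-methylhepta-3,6-dien-1-yl 2-methylpropanoate | C=C(C/C=C/[C@@](C)(O)COC(=O)C(C)C)[C@@H]1CC=C(COC(=O)C(C)C)[C@H](O)C1 | intermediate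
15 | (2R,3E)-2-hydroxy-2-methyl-6-[(1R)-4-{[(2-methylpropanoyl)oxy]methyl}-5-oxocyclohex-3-en-1-yl]hepta-3,6-dien-1-yl 2-methylpropanoate | C=C(C/C=C/[C@@](C)(O)COC(=O)C(C)C)[C@@H]1CC=C(COC(=O)C(C)C)C(=O)C1 | target

## Step count and risks

Total step count: 11. Longest linear sequence: 10 (steps 1–6 and 8–11); step 7 is a one-step side branch.

Steps most likely to fail:

1. Step 8. The catalyst may discriminate poorly between the methyl and acyloxymethyl flanks of the ketone, and the ee may be eroded further by uncatalysed, chelation-accelerated background addition and by enolization or self-aldol of the α-acyloxy ketone. The resulting epimers at the carbinol would be hard to separate because the other stereocenters are remote. Fallback: setting out from 7, the same bond is made at the alkyne oxidation level by zinc triflate/triethylamine/chiral β-amino alcohol-mediated enantioselective alkynylation of ethyl pyruvate, a two-point-binding α-keto ester. This should give ethyl (2R)-6-[(1R,5R)-5-(tert-butyldimethylsilyloxy)-4-[(tert-butyldimethylsilyloxy)methyl]cyclohex-3-en-1-yl]-2-hydroxy-2-methylhept-6-en-3-ynoate F1. Red-Al in THF then reduces the ester to CH2OH and, by trans-hydroalumination of the propargylic alkoxide, the alkyne to the E-alkene, giving (2R,3E)-6-[(1R,5R)-5-(tert-butyldimethylsilyloxy)-4-[(tert-butyldimethylsilyloxy)methyl]cyclohex-3-en-1-yl]-2-methylhepta-3,6-diene-1,2-diol F2. Primary-selective acylation with isobutyryl chloride and collidine brings the route back at 12.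

2. Step 3. The amide may abstract the wrong proton or attack the epoxide CH2, or the Lewis-acidic aluminium alkoxide may trigger a 1,2-hydride shift to a β-hydroxy ketone. Fallback: setting out from 3, the hydroxyl is silylated (TBSCl, imidazole) to tert-butyldimethyl{[(3R,4R,6R)-6-(prop-1-en-2-yl)-1-oxaspiro[2.5]octan-4-yl]oxy}silane F3. The epoxide is then opened homolytically with Cp2TiCl (from Cp2TiCl2 and Mn, THF); the tertiary radical is trapped by a second Ti(III) and loses a ring β-hydrogen, which should give [(4R,6R)-6-(tert-butyldimethylsilyloxy)-4-(prop-1-en-2-yl)cyclohex-1-en-1-yl]methanol F4. Silylation of the primary hydroxyl (TBSCl, imidazole) returns to the route at 5.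

3. Step 5. Site selectivity may be lost through competing electrophilic chlorination of the ring alkene or over-chlorination. Fallback: setting out from 4, the primary hydroxyl is silylated selectively (TBSCl 1.05 equiv, imidazole, CH2Cl2, 0 °C) to (1R,5R)-2-[(tert-butyldimethylsilyloxy)methyl]-5-(prop-1-en-2-yl)cyclohex-2-en-1-ol F5. MnO2 oxidation gives (5R)-2-[(tert-butyldimethylsilyloxy)methyl]-5-(prop-1-en-2-yl)cyclohex-2-en-1-one F6, in which the ring alkene is an enone and inert to HOCl. Ca(OCl)2/CO2 chlorination then gives (5R)-2-[(tert-butyldimethylsilyloxy)methyl]-5-(3-chloroprop-1-en-2-yl)cyclohex-2-en-1-one F7. Luche reduction (NaBH4, CeCl3, MeOH, −78 °C) should give the cis alcohol (1R,5R)-2-[(tert-butyldimethylsilyloxy)methyl]-5-(3-chloroprop-1-en-2-yl)cyclohex-2-en-1-ol F8, and TBSOTf/2,6-lutidine returns to the route at 6.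

Further compounds
F1 | step 8 | ethyl (2R)-6-[(1R,5R)-5-(tert-butyldimethylsilyloxy)-4-[(tert-butyldimethylsilyloxy)methyl]cyclohex-3-en-1-yl]-2-hydroxy-2-methylhept-6-en-3-ynoate | C=C(CC#C[C@@](C)(O)C(=O)OCC)[C@@H]1CC=C(CO[Si](C)(C)C(C)(C)C)[C@H](O[Si](C)(C)C(C)(C)C)C1
F2 | step 8 | (2R,3E)-6-[(1R,5R)-5-(tert-butyldimethylsilyloxy)-4-[(tert-butyldimethylsilyloxy)methyl]cyclohex-3-en-1-yl]-2-methylhepta-3,6-diene-1,2-diol | C=C(C/C=C/[C@@](C)(O)CO)[C@@H]1CC=C(CO[Si](C)(C)C(C)(C)C)[C@H](O[Si](C)(C)C(C)(C)C)C1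
F3 | step 3 | tert-butyldimethyl{[(3R,4R,6R)-6-(prop-1-en-2-yl)-1-oxaspiro[2.5]octan-4-yl]oxy}silane | C=C(C)[C@@H]1CC[C@@]2(CO2)[C@H](O[Si](C)(C)C(C)(C)C)C1
F4 | step 3 | [(4R,6R)-6-(tert-butyldimethylsilyloxy)-4-(prop-1-en-2-yl)cyclohex-1-en-1-yl]methanol | C=C(C)[C@@H]1CC=C(CO)[C@H](O[Si](C)(C)C(C)(C)C)C1
F5 | step 5 | (1R,5R)-2-[(tert-butyldimethylsilyloxy)methyl]-5-(prop-1-en-2-yl)cyclohex-2-en-1-ol | C=C(C)[C@@H]1CC=C(CO[Si](C)(C)C(C)(C)C)[C@H](O)C1
F6 | step 5 | (5R)-2-[(tert-butyldimethylsilyloxy)methyl]-5-(prop-1-en-2-yl)cyclohex-2-en-1-one | C=C(C)[C@@H]1CC=C(CO[Si](C)(C)C(C)(C)C)C(=O)C1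
F7 | step 5 | (5R)-2-[(tert-butyldimethylsilyloxy)methyl]-5-(3-chloroprop-1-en-2-yl)cyclohex-2-en-1-one | C=C(CCl)[C@@H]1CC=C(CO[Si](C)(C)C(C)(C)C)C(=O)C1
F8 | step 5 | (1R,5R)-2-[(tert-butyldimethylsilyloxy)methyl]-5-(3-chloroprop-1-en-2-yl)cyclohex-2-en-1-ol | C=C(CCl)[C@@H]1CC=C(CO[Si](C)(C)C(C)(C)C)[C@H](O)C1
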